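**Retrosynthetic overview**
1. Numbering used throughout: carbocycle C1 (CH–aryl), C2=C3 (CH3 on C3), C4H2, C5(CH3)2, C6H, with the carbinol carbon C7 on C6. The strategy rests on one feature: the two identical 5,7-dimethoxycoumarin-8-yl groups sit on C1 and C7, the β-carbon and the carbonyl carbon of a C6=C1 enal, so one arylboron reagent can make both aryl–carbon bonds.
2. C7–OH ⇒ C7 ketone 8 (late hydride addition, Felkin–Anh control from C6). C1–aryl and C7–aryl ⇒ dienal 2 + two molecules of boronic acid 6 (rhodium 1,4-addition, then acylative 1,2-coupling in the same flask; sets C1 and C6).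
3. Dienal 2 ⇒ two molecules of prenal 1 (amine-catalysed cyclodimerisation). Boronic acid 6 ⇒ citropten 3 (C8 iodination, Miyaura borylation, pinacol removal).
4. Ring order: the carbocycle is the only ring that is built (step 1). Both coumarin bicycles are bought intact in 3, and no ring closes after step 1.

Key step: step 5

Assumption: the sense of induction of the chiral diene ligand on this cyclic dienal cannot be assigned in advance; the route is written for the ligand antipode that adds the aryl group to the Si face of C1, the other antipode being equally available.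

**Step 1**
Reactants: 1 3-methylbut-2-enal (prenal), two molecules
Product: 2 4,6,6-trimethylcyclohexa-1,3-diene-1-carbaldehyde
Conditions: L-proline (cat.), EtOH, rt
Reagents that add atoms: none
Why: Amine-catalysed cyclodimerisation of a β-methyl enal (dienamine catalysis): the proline dienamine of one prenal (a 1-amino-3-methylbutadiene) and a second prenal combine in a formal [4+2] sense, CH2 terminus to the β-carbon and amino-bearing carbon to the α-carbon, and β-elimination of proline leaves the conjugated dienal with the formyl group next to the gem-dimethyl carbon; no stereocentre is formed.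

**Step 2**
Reactants: 3 5,7-dimethoxy-2H-chromen-2-one (citropten)
Product: 4 8-iodo-5,7-dimethoxy-2H-chromen-2-one
Conditions: NIS, TFA (cat.), MeCN, rt
Reagents that add atoms: N-iodosuccinimide, O=C1CCC(=O)N1I
Why: Electrophilic aromatic iodination with acid-activated NIS: C8 is ortho to the 7-methoxy group and to the ring oxygen and para to the 5-methoxy group and is the least encumbered activated position, whereas C6 lies between two methoxy groups and the pyranone C3 is not activated.

**Step 3**
Reactants: 4 8-iodo-5,7-dimethoxy-2H-chromen-2-one
Product: 5 5,7-dimethoxy-8-(4,4,5,5-tetramethyl-1,3,2-dioxaborolan-2-yl)-2H-chromen-2-one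
Conditions: B2pin2, Pd(dppf)Cl2 (cat.), KOAc, 1,4-dioxane, 90 °C
Reagents that add atoms: bis(pinacolato)diboron, CC1(C)OB(OC1(C)C)B1OC(C)(C)C(C)(C)O1
Why: Miyaura borylation (oxidative addition of Pd(0) into the C8–I bond, acetate-assisted transmetalation from the diboron, reductive elimination), in which the weak base KOAc leaves the lactone closed and the iodide compensates for the two ortho oxygen substituents.

**Step 4**
Reactants: 5 5,7-dimethoxy-8-(4,4,5,5-tetramethyl-1,3,2-dioxaborolan-2-yl)-2H-chromen-2-one
Product: 6 (5,7-dimethoxy-2-oxo-2H-chromen-8-yl)boronic acid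
Conditions: NaIO4, NH4OAc, acetone/H2O, rt
Reagents that add atoms: water, O
Why: Oxidative pinacol removal: the hydrolysis equilibrium of the boronic ester is pulled to the acid by periodate cleavage of the released pinacol, and the near-neutral medium at room temperature should keep protodeboronation of the 2,6-dioxygenated arylboronic acid slow.

**Step 5**
Reactants: 2 4,6,6-trimethylcyclohexa-1,3-diene-1-carbaldehyde; 6 (5,7-dimethoxy-2-oxo-2H-chromen-8-yl)boronic acid (two aryl groups transferred, reagent used in excess)
Product: 8 8-[(1S,6R)-6-(5,7-dimethoxy-2-oxo-2H-chromene-8-carbonyl)-3,5,5-trimethylcyclohex-2-en-1-yl]-5,7-dimethoxy-2H-chromen-2-one (C7 ketone; aryl on C1 trans to aroyl on C6), via trans-aldehyde 7 (not isolated)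
Conditions: [RhCl(C2H4)2]2 (cat.), chiral bicyclo[2.2.2]octadiene ligand Ph-bod* (cat., antipode as assumed), K3PO4 (0.5 equiv), 6 (2 equiv), dioxane/H2O 10:1, 50 °C; then 6 (2 equiv), acetone, P(t-Bu)3 (cat.), 80 °C; dilute HCl work-up
Reagents that add atoms: none
Why: Proposed new method: an aryl–rhodium(I) formed by transmetalation from 6 carbometalates the C6=C1 bond of 2 on the chiral-diene complex (C1–aryl bond) and water protonates the oxa-π-allyl rhodium to aldehyde 7; after acetone and the phosphine are added, a second aryl–rhodium inserts the C7=O group and the crowded rhodium alkoxide undergoes β-hydride elimination to the ketone (C7–aryl bond), the hydride being passed on to acetone. The closest known reaction types are the rhodium/chiral-diene 1,4-addition of arylboronic acids to enals and the rhodium-catalysed acylative coupling of aldehydes with arylboron reagents in acetone, and what is new is their union in one flask on a 2,4-dienal with a di-ortho-oxygenated aryl group. No ring is closed, since the carbocycle comes from 2 and both coumarins from 6. C1 is set by the diene ligand, which should leave only the Si face of the β-carbon open to aryl transfer (1S), C6 is set by thermodynamics because the enolisable formyl group settles trans to the C1 aryl group under the basic conditions before the second addition (6R), and C7 leaves as an sp2 carbon. The step needs 1,4-addition ahead of 1,6- and early 1,2-addition, which the diene ligand and the fully substituted δ-carbon C3 should secure, and it must spare the coumarin C3=C4 enoates, which are push–pull deactivated by the 5- and 7-methoxy groups and shielded at C4 by the peri 5-methoxy group. Because 6 is di-ortho-substituted and prone to protodeboronation it is used in excess in two portions with little water and a weak base, and the acidic work-up recloses any lactone opened by base.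

**Step 6**
Reactants: 8 the C7 ketone from step 5
Product: 9 8-[(1S,6R)-6-[(R)-(5,7-dimethoxy-2-oxo-2H-chromen-8-yl)(hydroxy)methyl]-3,5,5-trimethylcyclohex-2-en-1-yl]-5,7-dimethoxy-2H-chromen-2-one (IN0553)
Conditions: NaBH4, CeCl3·7H2O, MeOH/THF, −40 °C → 0 °C; aq. NH4Cl work-up
Reagents that add atoms: none
Why: Luche reduction under Felkin–Anh control: CeCl3 activates the shielded, non-conjugated C7 carbonyl (the di-ortho-substituted aryl ring is twisted out of its plane) and keeps borohydride off the coumarin enoates, and with the quaternary C5 as the large group anti to the incoming hydride and the C6–H on the side of approach the hydride should add to the Si face of C7 and give the 7R carbinol, while the neutral work-up protects the ionisable electron-rich benzylic alcohol.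

**Compound list**
1 | 3-methylbut-2-enal (prenal) | CC(C)=CC=O | starting material
2 | 4,6,6-trimethylcyclohexa-1,3-diene-1-carbaldehyde | CC1=CC=C(C=O)C(C)(C)C1 | intermediate
3 | 5,7-dimethoxy-2H-chromen-2-one (citropten) | COc1cc(OC)c2ccc(=O)oc2c1 | starting material
4 | 8-iodo-5,7-dimethoxy-2H-chromen-2-one | COc1cc(OC)c2ccc(=O)oc2c1I | intermediate
5 | 5,7-dimethoxy-8-(4,4,5,5-tetramethyl-1,3,2-dioxaborolan-2-yl)-2H-chromen-2-one | COc1cc(OC)c2ccc(=O)oc2c1B3OC(C)(C)C(C)(C)O3 | intermediate
6 | (5,7-dimethoxy-2-oxo-2H-chromen-8-yl)boronic acid | COc1cc(OC)c2ccc(=O)oc2c1B(O)O | intermediate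
7 | (1R,2S)-2-(5,7-dimethoxy-2-oxo-2H-chromen-8-yl)-4,6,6-trimethylcyclohex-3-ene-1-carbaldehyde (1S,6R in the target numbering, trans) | COc1cc(OC)c2ccc(=O)oc2c1[C@H]1C=C(C)CC(C)(C)[C@@H]1C=O | intermediate (formed in the flask, not isolated)
8 | 8-[(1S,6R)-6-(5,7-dimethoxy-2-oxo-2H-chromene-8-carbonyl)-3,5,5-trimethylcyclohex-2-en-1-yl]-5,7-dimethoxy-2H-chromen-2-one | COc1cc(OC)c2ccc(=O)oc2c1[C@H]1C=C(C)CC(C)(C)[C@@H]1C(=O)c1c(OC)cc(OC)c2ccc(=O)oc12 | intermediate
9 | 8-[(1S,6R)-6-[(R)-(5,7-dimethoxy-2-oxo-2H-chromen-8-yl)(hydroxy)methyl]-3,5,5-trimethylcyclohex-2-en-1-yl]-5,7-dimethoxy-2H-chromen-2-one (IN0553) | COc1cc(OC)c2ccc(=O)oc2c1[C@H]1C=C(C)CC(C)(C)[C@@H]1[C@@H](O)c1c(OC)cc(OC)c2ccc(=O)oc12 | target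

**Total step count:** 6
**Longest linear sequence:** 5 steps (3 → 4 → 5 → 6 → 8 → 9)

**Steps most likely to fail**

1. Step 5 (Proposed new method).
 - Risk: transmetalation and insertion of the di-ortho-substituted aryl–rhodium may be so slow that protodeboronation of 6 outruns one or both C–C bond formations. The second stage may also stop at protonation of the rhodium alkoxide instead of β-hydride elimination, and the phosphine-modified catalyst may not turn over beside the diene.
 - Fallback: it sets out from 2 and 6 and comes back at 8, using known reactions run separately. The first stage alone is run as a rhodium/chiral-diene 1,4-addition of an arylboronic acid to an enal (no acetone, limited 6, base-mediated equilibration) and aldehyde 7 is isolated. Then 7 and 6 are joined by rhodium(I)/phosphine-catalysed 1,2-addition of the arylboronic acid to the aldehyde in DME/H2O without a hydride acceptor, which should give the diaryl carbinol 8-[(1S,6R)-6-[(5,7-dimethoxy-2-oxo-2H-chromen-8-yl)(hydroxy)methyl]-3,5,5-trimethylcyclohex-2-en-1-yl]-5,7-dimethoxy-2H-chromen-2-one F1, with C7 not controlled. Dess–Martin oxidation (NaHCO3-buffered, CH2Cl2) then converts it into ketone 8, where the route resumes.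

2. Step 6.
 - Risk: facial selectivity at C7 may be poor or reversed if the aryl-bearing C1 rather than the quaternary C5 acts as the large group. Reduction of the shielded carbonyl may also be slow enough for borohydride to begin attacking the coumarin lactones.
 - Fallback: it sets out from aldehyde 7 (isolated as in the fallback above) and 6 and comes back at 9. C7 is created with the aryl group instead of hydride as the nucleophile, by rhodium-catalysed 1,2-addition of 6 to 7 in aqueous DME without a hydride acceptor. The same conformational bias that would send hydride to the wrong face of 8 should send the aryl group to the face of 7 that gives the 7R carbinol. It makes no compound outside the list (F0).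

3. Step 1.
 - Risk: linear aldol condensation of prenal to the open-chain trienal and oligomerisation may compete with the cyclodimerisation and leave little of 2.
 - Fallback: it does not set out from a numbered compound but from commercial isophorone (CC1=CC(=O)CC(C)(C)C1), and comes back at 2. The kinetic C6 enolate (LDA, THF, −78 °C) is formylated with ethyl formate to 6-(hydroxymethylene)-3,5,5-trimethylcyclohex-2-en-1-one F2. O-Alkylation with 2-iodopropane and K2CO3 in acetone gives 6-(isopropoxymethylene)-3,5,5-trimethylcyclohex-2-en-1-one F3. LiAlH4 (Et2O, 0 °C) reduces the carbonyl 1,2 to racemic 6-(isopropoxymethylene)-3,5,5-trimethylcyclohex-2-en-1-ol F4. Dilute aqueous acid ionises this allylic alcohol and hydrolyses the enol ether with allylic transposition, which should give dienal 2.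

**Further compounds**
F1 | step 5 | 8-[(1S,6R)-6-[(5,7-dimethoxy-2-oxo-2H-chromen-8-yl)(hydroxy)methyl]-3,5,5-trimethylcyclohex-2-en-1-yl]-5,7-dimethoxy-2H-chromen-2-one, C7 configuration not controlled | COc1cc(OC)c2ccc(=O)oc2c1[C@H]1C=C(C)CC(C)(C)[C@@H]1C(O)c1c(OC)cc(OC)c2ccc(=O)oc12
F0 | step 6 | none | none
F2 | step 1 | 6-(hydroxymethylene)-3,5,5-trimethylcyclohex-2-en-1-one | CC1=CC(=O)C(=CO)C(C)(C)C1
F3 | step 1 | 6-(isopropoxymethylene)-3,5,5-trimethylcyclohex-2-en-1-one | CC1=CC(=O)C(=COC(C)C)C(C)(C)C1
F4 | step 1 | 6-(isopropoxymethylene)-3,5,5-trimethylcyclohex-2-en-1-ol (racemic) | CC1=CC(O)C(=COC(C)C)C(C)(C)C1
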